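Assumption: Vogelin E has no stereocentre and is achiral. Its only stereoelement is the trisubstituted alkene, where CH2OH is trans to CH2Ar, so it is (E). I read "single enantiomer" as "single (E) isomer".

## Retrosynthetic overview
1. Vogelin E 9 ⇒ the (E)-enal triacetate 7, by removing three aryl acetates and a 1,2-reduction of the aldehyde.
2. 7 ⇒ 3'-allylgenistein triacetate 5 + methacrolein, by cross-metathesis across the trisubstituted C=C. This step sets the E geometry.
3. 5 ⇒ 4'-O-allylgenistein 3, by an aromatic Claisen rearrangement that makes the C3'–C bond, with the phenols trapped in situ as acetates.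
4. 3 ⇒ genistein + allyl bromide, by 4'-selective O-allylation of the 7,4'-dianion.
5. No ring is built. Rings A, B and C are bought intact in genistein, a bulk commercial isoflavone.

## Route

**Step 1**
Reactants: 1 genistein (5,7,4'-trihydroxyisoflavone); 2 allyl bromide
Product: 3 4'-O-allylgenistein, 5,7-dihydroxy-3-[4-(prop-2-enyloxy)phenyl]chromen-4-one
Conditions: t-BuOK (2.05 equiv), DMF, 0 °C, 30 min; then 2 (1.0 equiv), 0 °C → rt; chromatography to remove 7-O- and di-O-allyl by-products
Reagents that add atoms: allyl bromide, C=CCBr
Why: This is a Williamson etherification of the dianion, in which 7-O⁻ is a delocalised vinylogous carboxylate and the chelated 5-OH stays protonated, so the localised and more nucleophilic 4'-phenoxide takes the single equivalent of electrophile.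

**Step 2**
Reactants: 3; 4 acetic anhydride
Product: 5 3'-allylgenistein triacetate, 3-(4-acetoxy-3-allylphenyl)-4-oxo-4H-chromene-5,7-diyl diacetate
Conditions: Ac2O (10 equiv), PhNEt2, sealed tube/µW, 200–210 °C, 1–2 h; cool, DMAP (cat.), rt, 1 h
Reagents that add atoms: acetic anhydride, CC(=O)OC(C)=O (three acetyl groups)
Why: The aromatic Claisen [3,3] rearrangement gives one regioisomer because the two ortho positions (3'/5') are equivalent and the para position is blocked, and the anhydride traps the new 4'-OH and the 5,7-OH as acetates, which prevents dihydrobenzofuran formation and gives a CH2Cl2-soluble substrate.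

**Step 3**
Reactants: 5; 6 methacrolein
Product: 7 3-{4-acetoxy-3-[(2E)-3-methyl-4-oxobut-2-enyl]phenyl}-4-oxo-4H-chromene-5,7-diyl diacetate
Conditions: Hoveyda–Grubbs II (5 mol %, two portions), 6 (10 equiv, freshly distilled), 1,4-benzoquinone (10 mol %), CH2Cl2, 40 °C, 24 h
Reagents that add atoms: methacrolein, C=C(C)C=O (delivers =C(CH3)CHO; ethylene is lost)
Why: Olefin cross-metathesis of a type I allylarene with methacrolein gives the thermodynamic (E)-2-methyl-2-enal (typically >20:1 E), the electron-poor trisubstituted chromone C2=C3 is inert, benzoquinone suppresses allyl-to-propenyl isomerisation, and the 4'-OAc blocks 5-exo oxa-Michael closure onto the enal.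

**Step 4**
Reactants: 7
Product: 8 3-{4-acetoxy-3-[(2E)-4-hydroxy-3-methylbut-2-enyl]phenyl}-4-oxo-4H-chromene-5,7-diyl diacetate
Conditions: NaBH4 (1.0 equiv), CeCl3·7H2O (1.2 equiv), MeOH/THF 1:1, −40 → −20 °C, 20 min; acetone, then aq NH4Cl
Reagents that add atoms: none (H only)
Why: The Luche reduction gives clean 1,2-reduction of the aldehyde with the E geometry retained, the vinylogous-ester chromone carbonyl is far less electrophilic at this temperature, and any partial acetate loss does not matter because all acetates come off next.

**Step 5**
Reactants: 8
Product: 9 Vogelin E, 5,7-dihydroxy-3-{4-hydroxy-3-[(2E)-4-hydroxy-3-methylbut-2-enyl]phenyl}chromen-4-one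
Conditions: K2CO3 (4 equiv), MeOH, 0 °C → rt, 1 h; bring to pH ~6 with aq NH4Cl/citrate buffer, extract with EtOAc
Reagents that add atoms: none (three acetyls leave as MeOAc; H only is gained)
Why: Base-catalysed transesterification of the activated aryl acetates is fast and too mild to open the C ring, and the base-labile protecting groups plus near-neutral work-up avoid acid ionisation of the allylic alcohol and cyclisation onto the ortho phenol.

## Compound list
1 | Genistein | O=c1c(-c2ccc(O)cc2)coc2cc(O)cc(O)c12 | starting material
2 | Allyl bromide | C=CCBr | starting material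
3 | 4'-O-Allylgenistein | C=CCOc1ccc(-c2coc3cc(O)cc(O)c3c2=O)cc1 | intermediate
4 | Acetic anhydride | CC(=O)OC(C)=O | starting material
5 | 3'-Allylgenistein triacetate | C=CCc1cc(-c2coc3cc(OC(C)=O)cc(OC(C)=O)c3c2=O)ccc1OC(C)=O | intermediate
6 | Methacrolein | C=C(C)C=O | starting material
7 | (E)-Enal triacetate | C/C(=C\Cc1cc(-c2coc3cc(OC(C)=O)cc(OC(C)=O)c3c2=O)ccc1OC(C)=O)C=O | intermediate
8 | (E)-Allylic alcohol triacetate | C/C(=C\Cc1cc(-c2coc3cc(OC(C)=O)cc(OC(C)=O)c3c2=O)ccc1OC(C)=O)CO | intermediate
9 | Vogelin E | C/C(=C\Cc1cc(-c2coc3cc(O)cc(O)c3c2=O)ccc1O)CO | target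

## Summary
Total step count: 5. Longest linear sequence: 5.

Steps most likely to fail, each with one fallback:
1. **Step 1, 4'- versus 7-O selectivity, over-alkylation and a modest yield.** Fallback: stop differentiating the genistein hydroxyls and assemble the skeleton convergently.
   - Make 3-iodo-5,7-bis(MOM-oxy)chromone from 2,4,6-trihydroxyacetophenone (MOMCl; DMF-DMA; I2).
   - Suzuki–Miyaura couple it with the pinacol boronate of 2-allyl-4-bromophenol.
   - Remove the MOM groups at the acid-tolerant allyl stage and peracetylate, which rejoins the route at 5.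
2. **Step 3, cross-metathesis stalling or isomerising the allyl group to propenyl.** Fallback: build the olefin by carbonyl olefination instead. Lemieux–Johnson cleavage of 5 (OsO4 cat., NaIO4) gives the arylacetaldehyde, and an E-selective Wittig reaction with the stabilised ylide Ph3P=C(CH3)CHO gives the same enal 7.
3. **Step 2, decomposition or incomplete trapping in the 200 °C Claisen/acetylation.** Fallback: form the C3'–allyl bond by cross-coupling.
   - Make 3'-bromogenistein from phloroglucinol and 3-bromo-4-hydroxyphenylacetic acid (BF3·OEt2 acylation, then DMF/MsCl ring closure).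
   - Peracetylate it.
   - Stille allylation with allyltributylstannane/Pd(0) then gives 5.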